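**Plan**
Retrosynthesis: the C15 aldehyde and the 13,14-epoxide go back to an E-allylic alcohol, the 3α-acetate to a C3 ketone, and the C4 methyl group and H-5 to a Δ4-3-keto-19-ester; then C5–C6 and C9–C10 are cut together.
Enabling feature: in ring A the oxygen on C3 is para to the methyl-bearing quaternary C10 and ortho to the carboxyl-bearing C4, so ring A is a dearomatized 5-methylsalicylate whose C5 (as aryl iodide) and para carbon C10 (as phenoxide) are the two bonding sites.
Forward: arene 5 (3 steps) and dienyl carbonate 13 (5 steps from geraniol, carrying C6–C9, C17 and the whole side chain) are joined in step 9, which closes ring B onto the flat ring A; ring A is then reduced and functionalised (steps 10–13) and the side chain finished (steps 14–16).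
Stereochemistry: C9 and C10 from the chiral palladium catalyst and a chair-like closure in step 9; C5 and C4 from the dissolving-metal reductive methylation; C3 from LiBH(s-Bu)3; C13/C14 from D-(−)-diethyl tartrate; the 13E geometry from geraniol.

Key step: step 9

Remark: decalin compounds carry labdane locants (α below, β above the ring in the usual drawing); the ligand antipode taken in step 9 is whichever gives the drawn series in a pilot run.

**Route**

Step 1
Reactants: 1 2-methoxy-5-methylbenzoic acid
Product: 3 2-iodo-6-methoxy-3-methylbenzoic acid, via dilithio species 2 (not isolated)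
Conditions: s-BuLi (2.2 equiv), TMEDA (2.2 equiv), THF, −78 °C; then I2, −78 to 23 °C; aq HCl, Na2S2O3
Reagents that add atoms: iodine, II
Why: Carboxylate-directed ortho-lithiation (directed ortho-metalation) with s-BuLi/TMEDA should remove the hydrogen next to the lithium carboxylate, not the one next to the methoxy group, and iodine quenches the aryllithium.

Step 2
Reactants: 3 2-iodo-6-methoxy-3-methylbenzoic acid
Product: 4 6-hydroxy-2-iodo-3-methylbenzoic acid
Conditions: BBr3 (2.5 equiv), CH2Cl2, −78 to 0 °C; then H2O
Reagents that add atoms: none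
Why: Lewis-acid cleavage of the aryl methyl ether (BBr3 demethylation), helped by chelation to the neighbouring carboxyl group; the aryl iodide is inert.

Step 3
Reactants: 4 6-hydroxy-2-iodo-3-methylbenzoic acid
Product: 5 methyl 6-hydroxy-2-iodo-3-methylbenzoate
Conditions: MeI (1.2 equiv), KHCO3 (1.2 equiv), DMF, 23 °C
Reagents that add atoms: iodomethane, CI
Why: SN2 O-alkylation of the carboxylate; the weak base leaves the hydrogen-bonded phenol un-ionised, so only the ester should form.

Step 4
Reactants: 6 geraniol
Product: 7 geranyl triisopropylsilyl ether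
Conditions: i-Pr3SiCl, imidazole, DMF, 23 °C
Reagents that add atoms: chlorotri(propan-2-yl)silane, CC(C)[Si](Cl)(C(C)C)C(C)C
Why: Silylation of the primary alcohol; this silyl ether has no aryl group and no leaving-group character, which the palladium and dissolving-metal steps require.

Step 5
Reactants: 7 geranyl triisopropylsilyl ether
Product: 8 6,7-epoxygeranyl triisopropylsilyl ether (racemic)
Conditions: mCPBA (1.0 equiv), NaHCO3, CH2Cl2, −20 to 0 °C
Reagents that add atoms: 3-chloroperbenzoic acid, OOC(=O)c1cccc(Cl)c1
Why: Prilezhaev epoxidation; the distal trisubstituted alkene is more electron-rich than the one bearing the allylic oxygen and should react first (the epoxide stereocentre is destroyed in step 6).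

Step 6
Reactants: 8 6,7-epoxygeranyl triisopropylsilyl ether
Product: 10 (4E)-4-methyl-6-[(triisopropylsilyl)oxy]hex-4-enal, via diol 9 (not isolated)
Conditions: HIO4·2H2O (1.2 equiv), THF/H2O, 0 °C
Reagents that add atoms: none
Why: Acid-catalysed epoxide hydrolysis followed by periodate glycol cleavage (Malaprade reaction) should give the aldehyde and acetone without touching the E-alkene.

Step 7
Reactants: 10 (4E)-4-methyl-6-[(triisopropylsilyl)oxy]hex-4-enal; 11 1,4-dibromobut-2-yne
Product: 12 (7E)-7-methyl-3-methylidene-9-[(triisopropylsilyl)oxy]nona-1,7-dien-4-ol (racemic)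
Conditions: In metal powder (1.5 equiv), THF/H2O (1:1), 23 °C
Reagents that add atoms: none
Why: Barbier-type indium-mediated buta-1,3-dien-2-ylation of the aldehyde in water places the carbinol carbon next to the 1,1-disubstituted alkene; its configuration is irrelevant because step 9 erases it.

Step 8
Reactants: 12 (7E)-7-methyl-3-methylidene-9-[(triisopropylsilyl)oxy]nona-1,7-dien-4-ol
Product: 13 methyl (7E)-7-methyl-3-methylidene-9-[(triisopropylsilyl)oxy]nona-1,7-dien-4-yl carbonate (racemic)
Conditions: ClCO2Me, pyridine, DMAP (cat.), CH2Cl2, 0 °C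
Reagents that add atoms: methyl chloroformate, COC(Cl)=O
Why: Acylation of the secondary allylic alcohol to the methyl carbonate, the leaving group for π-allyl formation.

Step 9
Reactants: 13 methyl (7E)-7-methyl-3-methylidene-9-[(triisopropylsilyl)oxy]nona-1,7-dien-4-yl carbonate; 5 methyl 6-hydroxy-2-iodo-3-methylbenzoate
Product: 16 methyl 3-oxo-15-[(triisopropylsilyl)oxy]-18-norlabda-1,4,8(17),13E-tetraen-19-oate, via alkylborane 14 (not isolated), via aryl allyl carbonate 15 (not isolated)
Conditions: 9-BBN-H (1.0 equiv), THF, 0 to 23 °C; then 5, Pd2(dba)3 (2.5 mol%), trans-N,N'-bis[2-(diphenylphosphino)benzoyl]cyclohexane-1,2-diamine (7.5 mol%, antipode chosen for the 9S,10R product), K3PO4 (3 equiv), H2O (3 equiv), THF/DMF, 23 to 50 °C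
Reagents that add atoms: none
Why: Proposed new method: 9-BBN should hydroborate only the monosubstituted vinyl group of 13 (the 1,1-disubstituted alkene is shielded by the branched carbonate-bearing carbon), and one zerovalent palladium catalyst should then couple the primary alkylborane 14 with the aryl iodide at C5 (oxidative addition, transmetalation, reductive elimination; C5–C6) and ionise the allylic carbonate to a π-allylpalladium complex that the phenoxide attacks through its para carbon C10 at C9 (C9–C10), which dearomatises ring A to the cross-conjugated dienone ester. The closest known reactions are the B-alkyl Suzuki–Miyaura coupling and the palladium-catalysed intramolecular dearomative allylic alkylation (Tsuji–Trost type) of para-substituted phenols; new is their merger in one flask and the closure of a fused ring. Ring B closes by six-membered attack on the substituted allyl terminus C9 (6-exo with respect to C8=C17, which remains as the exocyclic methylene), since attack at the CH2 terminus C17 would need an eight-membered ring. C10 and C9 are set together: the two faces of the π-allyl unit interconvert through its unsubstituted terminus, so the chiral bisphosphine should select one of them (dynamic kinetic asymmetric transformation of the racemic carbonate), and a chair-like closure with the side chain pseudo-equatorial should put H-9 anti to the C10 methyl group. The step needs C- over O-allylation and para (C10) over ortho (C4) attack: the phenol oxygen cannot reach the tethered allyl unit and intermolecular O-allylation is reversible under zerovalent palladium, while closure at the ester-bearing C4 would give a non-conjugated ortho-quinoid ketone that can re-ionise, so the conjugated para product should accumulate. It also needs the aryl–alkyl coupling to outrun allyl–alkyl self-coupling of 14, which fast oxidative addition of the aryl iodide and slow reductive elimination from alkyl(allyl)palladium should secure.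

Step 10
Reactants: 16 methyl 3-oxo-15-[(triisopropylsilyl)oxy]-18-norlabda-1,4,8(17),13E-tetraen-19-oate
Product: 17 methyl 3-oxo-15-[(triisopropylsilyl)oxy]-18-norlabda-4,8(17),13E-trien-19-oate
Conditions: Cu(OAc)2·H2O (5 mol%), 1,2-bis(diphenylphosphino)benzene (5 mol%), MeSiH(OEt)2 (1.5 equiv), t-BuOH (1.5 equiv), toluene, 23 °C
Reagents that add atoms: none
Why: Copper hydride conjugate reduction should deliver hydride only to the unsubstituted β-carbon C1, as in known CuH reductions of 4,4-disubstituted cyclohexadienones, because the other β-carbon C5 is fully substituted and flanked by the quaternary C10; the isolated alkenes are inert.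

Step 11
Reactants: 17 methyl 3-oxo-15-[(triisopropylsilyl)oxy]-18-norlabda-4,8(17),13E-trien-19-oate
Product: 19 methyl 3-oxo-15-[(triisopropylsilyl)oxy]labda-8(17),13E-dien-19-oate, via lithium enolate 18 (not isolated)
Conditions: Li (2.2 equiv, added to a faint persistent blue), NH3(l)/THF, t-BuOH (1.0 equiv), −78 °C; then MeI (5 equiv), −78 to −33 °C
Reagents that add atoms: iodomethane, CI
Why: Dissolving-metal (Birch-type) reduction of the enone ester with enolate trapping (reductive alkylation): axial protonation of the C5 carbanion should give the trans-fused enolate, and methyl iodide should enter C4 from the α face, away from the axial C10 methyl group, leaving the ester β.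

Step 12
Reactants: 19 methyl 3-oxo-15-[(triisopropylsilyl)oxy]labda-8(17),13E-dien-19-oate
Product: 20 methyl 3α-hydroxy-15-[(triisopropylsilyl)oxy]labda-8(17),13E-dien-19-oate
Conditions: LiBH(s-Bu)3 (1.5 equiv), THF, −78 to −40 °C; then H2O
Reagents that add atoms: none
Why: Ketone reduction with a bulky trialkylborohydride: equatorial approach of hydride to C3 should give the axial 3α-alcohol, and the hindered C19 ester is not reduced at this temperature.

Step 13
Reactants: 20 methyl 3α-hydroxy-15-[(triisopropylsilyl)oxy]labda-8(17),13E-dien-19-oate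
Product: 21 methyl 3α-acetoxy-15-[(triisopropylsilyl)oxy]labda-8(17),13E-dien-19-oate
Conditions: Ac2O, DMAP, pyridine, 40 °C
Reagents that add atoms: acetic anhydride, CC(=O)OC(C)=O
Why: DMAP-catalysed acylation of the hindered axial secondary alcohol.

Step 14
Reactants: 21 methyl 3α-acetoxy-15-[(triisopropylsilyl)oxy]labda-8(17),13E-dien-19-oate
Product: 22 methyl 3α-acetoxy-15-hydroxylabda-8(17),13E-dien-19-oate
Conditions: n-Bu4NF (1.2 equiv), AcOH (1.2 equiv), THF, 0 to 23 °C
Reagents that add atoms: none
Why: Fluoride cleavage of the silyl ether; buffering with acetic acid protects the secondary acetate.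

Step 15
Reactants: 22 methyl 3α-acetoxy-15-hydroxylabda-8(17),13E-dien-19-oate
Product: 23 methyl (13R,14R)-3α-acetoxy-13,14-epoxy-15-hydroxylabd-8(17)-en-19-oate
Conditions: Ti(OiPr)4 (10 mol%), D-(−)-diethyl tartrate (12 mol%), t-BuOOH (2 equiv, anhydrous), 4 Å molecular sieves, CH2Cl2, −20 °C
Reagents that add atoms: tert-butyl hydroperoxide, CC(C)(C)OO
Why: Sharpless asymmetric epoxidation: the D-(−)-tartrate should deliver oxygen to the face of the E-allylic alcohol that gives the (13R,14R)-epoxy alcohol (the sense that turns geraniol into its (2R,3R)-epoxide), and the exocyclic alkene, having no allylic hydroxyl, is not touched.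

Step 16
Reactants: 23 methyl (13R,14R)-3α-acetoxy-13,14-epoxy-15-hydroxylabd-8(17)-en-19-oate
Product: 24 methyl (13R,14S)-3α-acetoxy-13,14-epoxy-15-oxolabd-8(17)-en-19-oate (CNP0145900.1)
Conditions: Dess–Martin periodinane (1.3 equiv), NaHCO3, CH2Cl2, 0 to 23 °C
Reagents that add atoms: none
Why: Buffered Dess–Martin oxidation of the primary epoxy alcohol to the epoxy aldehyde should proceed without epoxide opening; the descriptor at C14 changes to S only because the substituent priorities change.

**Compound list**
1 | 2-methoxy-5-methylbenzoic acid | COc1ccc(C)cc1C(=O)O | starting material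
2 | lithium 2-lithio-6-methoxy-3-methylbenzoate (not isolated) | COc1ccc(C)c([Li])c1C(=O)O[Li] | intermediate
3 | 2-iodo-6-methoxy-3-methylbenzoic acid | COc1ccc(C)c(I)c1C(=O)O | intermediate
4 | 6-hydroxy-2-iodo-3-methylbenzoic acid | Oc1ccc(C)c(I)c1C(=O)O | intermediate
5 | methyl 6-hydroxy-2-iodo-3-methylbenzoate | COC(=O)c1c(O)ccc(C)c1I | intermediate
6 | geraniol, (2E)-3,7-dimethylocta-2,6-dien-1-ol | CC(C)=CCC/C(C)=C/CO | starting material
7 | geranyl triisopropylsilyl ether | CC(C)=CCC/C(C)=C/CO[Si](C(C)C)(C(C)C)C(C)C | intermediate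
8 | {[(2E)-5-(3,3-dimethyloxiran-2-yl)-3-methylpent-2-en-1-yl]oxy}tri(propan-2-yl)silane (racemic) | CC1(C)OC1CC/C(C)=C/CO[Si](C(C)C)(C(C)C)C(C)C | intermediate
9 | (6E)-2,6-dimethyl-8-[(triisopropylsilyl)oxy]oct-6-ene-2,3-diol (not isolated) | CC(C)(O)C(O)CC/C(C)=C/CO[Si](C(C)C)(C(C)C)C(C)C | intermediate
10 | (4E)-4-methyl-6-[(triisopropylsilyl)oxy]hex-4-enal | O=CCC/C(C)=C/CO[Si](C(C)C)(C(C)C)C(C)C | intermediate
11 | 1,4-dibromobut-2-yne | BrCC#CCBr | starting material
12 | (7E)-7-methyl-3-methylidene-9-[(triisopropylsilyl)oxy]nona-1,7-dien-4-ol (racemic) | C=CC(=C)C(O)CC/C(C)=C/CO[Si](C(C)C)(C(C)C)C(C)C | intermediate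
13 | methyl (7E)-7-methyl-3-methylidene-9-[(triisopropylsilyl)oxy]nona-1,7-dien-4-yl carbonate (racemic) | C=CC(=C)C(OC(=O)OC)CC/C(C)=C/CO[Si](C(C)C)(C(C)C)C(C)C | intermediate
14 | 9-[(7E)-4-(methoxycarbonyloxy)-7-methyl-3-methylidene-9-(triisopropylsilyloxy)non-7-en-1-yl]-9-borabicyclo[3.3.1]nonane (not isolated) | COC(=O)OC(CC/C(C)=C/CO[Si](C(C)C)(C(C)C)C(C)C)C(=C)CCB1C2CCCC1CCC2 | intermediate
15 | methyl 6-hydroxy-2-[(7E)-4-(methoxycarbonyloxy)-7-methyl-3-methylidene-9-(triisopropylsilyloxy)non-7-en-1-yl]-3-methylbenzoate (not isolated) | COC(=O)c1c(O)ccc(C)c1CCC(=C)C(OC(=O)OC)CC/C(C)=C/CO[Si](C(C)C)(C(C)C)C(C)C | intermediate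
16 | methyl 3-oxo-15-[(triisopropylsilyl)oxy]-18-norlabda-1,4,8(17),13E-tetraen-19-oate (9α-H, 10β-methyl) | COC(=O)C1=C2CCC(=C)[C@H](CC/C(C)=C/CO[Si](C(C)C)(C(C)C)C(C)C)[C@@]2(C)C=CC1=O | intermediate
17 | methyl 3-oxo-15-[(triisopropylsilyl)oxy]-18-norlabda-4,8(17),13E-trien-19-oate | COC(=O)C1=C2CCC(=C)[C@H](CC/C(C)=C/CO[Si](C(C)C)(C(C)C)C(C)C)[C@@]2(C)CCC1=O | intermediate
18 | lithium 3,4-enolate of methyl 3-oxo-15-[(triisopropylsilyl)oxy]-18-norlabda-8(17),13E-dien-19-oate, 5α-H (not isolated) | C=C1CC[C@@H]2[C@](C)(CCC(O[Li])=C2C(=O)OC)[C@H]1CC/C(C)=C/CO[Si](C(C)C)(C(C)C)C(C)C | intermediate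
19 | methyl 3-oxo-15-[(triisopropylsilyl)oxy]labda-8(17),13E-dien-19-oate (4α-methyl, 5α-H) | C=C1CC[C@@H]2[C@](C)(CCC(=O)[C@]2(C)C(=O)OC)[C@H]1CC/C(C)=C/CO[Si](C(C)C)(C(C)C)C(C)C | intermediate
20 | methyl 3α-hydroxy-15-[(triisopropylsilyl)oxy]labda-8(17),13E-dien-19-oate | C=C1CC[C@@H]2[C@](C)(CC[C@@H](O)[C@]2(C)C(=O)OC)[C@H]1CC/C(C)=C/CO[Si](C(C)C)(C(C)C)C(C)C | intermediate
21 | methyl 3α-acetoxy-15-[(triisopropylsilyl)oxy]labda-8(17),13E-dien-19-oate | C=C1CC[C@@H]2[C@](C)(CC[C@@H](OC(C)=O)[C@]2(C)C(=O)OC)[C@H]1CC/C(C)=C/CO[Si](C(C)C)(C(C)C)C(C)C | intermediate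
22 | methyl 3α-acetoxy-15-hydroxylabda-8(17),13E-dien-19-oate | C=C1CC[C@@H]2[C@](C)(CC[C@@H](OC(C)=O)[C@]2(C)C(=O)OC)[C@H]1CC/C(C)=C/CO | intermediate
23 | methyl (13R,14R)-3α-acetoxy-13,14-epoxy-15-hydroxylabd-8(17)-en-19-oate | C=C1CC[C@@H]2[C@](C)(CC[C@@H](OC(C)=O)[C@]2(C)C(=O)OC)[C@H]1CC[C@@]1(C)O[C@@H]1CO | intermediate
24 | methyl (13R,14S)-3α-acetoxy-13,14-epoxy-15-oxolabd-8(17)-en-19-oate (CNP0145900.1) | C=C1CC[C@@H]2[C@](C)(CC[C@@H](OC(C)=O)[C@]2(C)C(=O)OC)[C@H]1CC[C@@]1(C)O[C@@H]1C=O | target

**Count and risks**
Total steps: 16. Longest linear sequence: 13 (steps 4–16, from geraniol).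

Steps most likely to fail:

1. Step 9 (Proposed new method). The allylic carbonate may ionise before the aryl–alkyl coupling, so that allyl transfer between molecules (O-allylation, allyl–alkyl coupling, oligomer formation) outruns ring closure; the ring may close at the ortho carbon C4; the ligand may discriminate the allyl faces poorly. The fallback uses known reactions, sets out from 12 and comes back at 16. Silylation of 12 (Et3SiCl, imidazole) gives triethylsilyl ether F1, so that no leaving group is present during the coupling. Hydroboration (9-BBN-H) and B-alkyl Suzuki–Miyaura coupling with 5 (PdCl2(dppf), K3PO4, DMF/H2O) give coupled phenol F2. Pyridinium p-toluenesulfonate in MeOH removes only the triethylsilyl group and gives hydroxy phenol F3. Methyl chloroformate/pyridine at −20 °C should acylate the aliphatic hydroxyl in preference to the hydrogen-bonded salicylate hydroxyl and gives 15, now isolated. Compound 15 is then closed to 16 in a separate intramolecular asymmetric Tsuji–Trost dearomatization (Pd2(dba)3, the same chiral bisphosphine, K2CO3, dioxane), so that each palladium event can be optimised alone.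

2. Step 11. The dissolving metal may cleave the allylic C15–O bond or reduce beyond the enolate stage. The fallback sets out from 17 and comes back at 19. The silyl ether is removed first (n-Bu4NF, AcOH) to give allylic alcohol F4, whose lithium alkoxide resists C–O cleavage. Li/NH3 (one further equivalent) and then MeI give hydroxy keto ester F5, and re-silylation (i-Pr3SiCl, imidazole) returns to 19.

3. Step 10. Site selectivity may be lost, with hydride delivery to the ester-activated C5 or to both enone double bonds. The fallback sets out from 16 and comes back at 19. The copper hydride step is left out and the dissolving-metal reductive methylation (Li, NH3/THF, t-BuOH; MeI) is run on the dienone ester itself. The first two electrons should enter the doubly activated C4=C5 bond, and the resulting cross-conjugated enolate should resist further reduction; this gives Δ1-enone F6. 1,4-Reduction of its β-unsubstituted enone with LiBH(s-Bu)3 (THF, −78 °C, aqueous work-up) returns to 19.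

**Further compounds**
F1 | step 9 | triethyl{[(7E)-7-methyl-3-methylidene-9-(triisopropylsilyloxy)nona-1,7-dien-4-yl]oxy}silane | C=CC(=C)C(O[Si](CC)(CC)CC)CC/C(C)=C/CO[Si](C(C)C)(C(C)C)C(C)C
F2 | step 9 | methyl 6-hydroxy-3-methyl-2-[(7E)-7-methyl-3-methylidene-4-(triethylsilyloxy)-9-(triisopropylsilyloxy)non-7-en-1-yl]benzoate | COC(=O)c1c(O)ccc(C)c1CCC(=C)C(O[Si](CC)(CC)CC)CC/C(C)=C/CO[Si](C(C)C)(C(C)C)C(C)C
F3 | step 9 | methyl 6-hydroxy-2-[(7E)-4-hydroxy-7-methyl-3-methylidene-9-(triisopropylsilyloxy)non-7-en-1-yl]-3-methylbenzoate | COC(=O)c1c(O)ccc(C)c1CCC(=C)C(O)CC/C(C)=C/CO[Si](C(C)C)(C(C)C)C(C)C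
F4 | step 11 | methyl 15-hydroxy-3-oxo-18-norlabda-4,8(17),13E-trien-19-oate | COC(=O)C1=C2CCC(=C)[C@H](CC/C(C)=C/CO)[C@@]2(C)CCC1=O
F5 | step 11 | methyl 15-hydroxy-3-oxolabda-8(17),13E-dien-19-oate | C=C1CC[C@@H]2[C@](C)(CCC(=O)[C@]2(C)C(=O)OC)[C@H]1CC/C(C)=C/CO
F6 | step 10 | methyl 3-oxo-15-[(triisopropylsilyl)oxy]labda-1,8(17),13E-trien-19-oate | C=C1CC[C@@H]2[C@](C)(C=CC(=O)[C@]2(C)C(=O)OC)[C@H]1CC/C(C)=C/CO[Si](C(C)C)(C(C)C)C(C)C
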